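Assumption: the target is treated as the 2-hydroxy-1,4-benzoquinone tautomer written in the SMILES, with thirteen methylene groups between the two ring carbons; it is achiral, so no stereodescriptor is needed.

## Structural features

The target (C29H40O8) consists of two identical 2-hydroxy-5-methoxy-6-methyl-1,4-benzoquinone rings, each bonded through its C3 to one terminus (C1 and C13) of an unbranched tridecane-1,13-diyl chain. There is no ring fusion and no stereocentre. A mirror plane passes through the central chain carbon C7, so the centre of the molecule is an atom and not a bond: the odd chain excludes every plan that joins two identical halves at a central C–C bond. Each ring is fully substituted in the order C1=O, C2–OH, C3–chain, C4=O, C5–OMe, C6–Me, so the methylated oxygen sits next to the ring methyl and the free hydroxyl next to the chain. These two oxygen sites differ only in having a methyl or a primary alkyl neighbour, so telling them apart once both carbon substituents are in place is the real difficulty; the C–C bonds are simple by comparison. The fragile groups are the hydroxyquinone (a vinylogous acid, easily O-alkylated, reduced or degraded by base and oxidants) and the methoxyquinone (a vinylogous ester, open to exchange or hydrolysis). The key step exploits the fact that C3 is the one ring carbon that would carry hydrogen if the chain were removed: in the monomeric quinone it is the only C–H, flanked by C2–OH and C4=O and β to the C1 carbonyl, so a carbon radical born at a chain terminus can add nowhere else, and the (CH2)13 chain is a C15 α,ω-diacid less two molecules of CO2.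

## Logic of the disconnections

**8 to 5 (twice) and 6, by way of 7.** The bonds cut are the two C(sp2)–C(sp3) bonds between ring carbon C3 of each quinone and chain carbons C1 and C13 of 8; in the forward sense the two C–CO2H bonds of 6 are lost as CO2. The cut is made there because each ring of 8 is 5 with its single ring hydrogen replaced, and the chain is 6 less two CO2. The OMe-beside-Me, OH-beside-chain pattern is therefore already written into 5 and cannot be scrambled. The gain is large: a C29 bis-quinone falls to a C8 quinone used twice and a purchasable diacid, with no protecting group and no redox adjustment after the coupling; 7 is the half-way compound. The demand on the forward step is that each primary radical born at a terminus of 6 or 7 adds to C3 of 5 faster than it is lost, that both carboxyl groups react, and that the hydroxyquinone and the vinylogous ester survive a peroxydisulfate oxidant in warm aqueous acid.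

**5 to 3, by way of 4.** The bonds cut are the three O–acetyl bonds, together with a two-electron change of oxidation level. The free hydroxyquinone is released only at the end from a stable aromatic triester that can be stored and purified. The demand is deacetylation without loss of the aryl methyl ether, and oxidation of 4 in the absence of methanol (the vinylogous acid of 5 would esterify) and without oxidative coupling at the free ring carbon.

**3 to 2.** The bond cut is the ring C–O bond at the carbon para to the methoxy-bearing carbon (C5 of 2), plus two O–acetyl bonds. The third oxygen is introduced at the quinone level under the direction of the methoxy group already present. The gain is that the OMe/Me relation never has to be made: it is carried from the start. The demand is addition at C5 and not at C6 of 2.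

**2 to 1.** The bond cut is the C–O bond para to the phenolic hydroxyl. This leads to a purchasable phenol that already holds the methoxy and methyl groups on neighbouring carbons. The demand is para-selective oxidation of a phenol with a free para position.

## Other disconnections considered

Alternative 1: the first that comes to mind. The cut is at the same two ring–chain bonds, but at the arene oxidation level and with polar reactivity. The forward key step is a twofold alkylation of the aryllithium of 1,2,4,5-tetramethoxy-3-methylbenzene A1 with 1,13-dibromotridecane A2 to give the bis-arene A3. Oxidative demethylation with (NH4)2Ce(NO3)6 then gives the bis(2,5-dimethoxyquinone) A4, and one methyl group per ring must finally be removed. The chosen plan is preferred because in A4 the two methoxy groups of each ring are both vinylogous esters, one flanked by CH3 and one by CH2R. Nothing in the structure lets hydroxide or acid tell them apart, so each ring would be expected to give both hydroxy isomers and the bis-quinone three constitutional isomers of near-identical polarity. The chosen plan decides OMe versus OH before the chain exists, at a stage where the directing is done by a methoxy group against a hydrogen, not by a methyl against an alkyl.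

Alternative 2: the cut is at the chain bonds C6–C7 and C7–C8, at the atom through which the mirror plane passes. The forward key step is a twofold alkylation of tosylmethyl isocyanide, as a one-carbon linchpin, with the ω-bromohexyl arene A5, followed by hydrolysis to the symmetric ketone A6 and deoxygenation to A3. This uses the odd chain well, but it spends three operations on a carbonyl that is then deleted. It also arrives at A3, that is, at the unsolved regiochemical problem of Alternative 1: it simplifies the easy part (the chain) and leaves the hard part (the rings) untouched.

Alternative 3: the cut is, in each quinone ring, at the C–C bond between a carbonyl carbon and its alkyl-bearing neighbour, so that both rings are made last from a four-membered ring and an alkyne terminus of the chain. The forward key step is a twofold addition of dilithiated heptadeca-1,16-diyne A7 to 3-methoxy-4-methylcyclobut-3-ene-1,2-dione A8 to give the bis(4-alkynyl-4-hydroxycyclobutenone) A9, then a twofold thermal Moore ring expansion (electrocyclic opening to a vinylketene, closure onto the alkyne, hydrogen transfer). The mechanism fixes where the substituents land. The acetylide adds to the ketone-like carbonyl of A8 (the one not conjugated with the methoxy group), the alkyne substituent ends beside the former ketene carbonyl, and the other alkyne carbon receives hydrogen. The product would therefore be bis-quinone A10, with the chain para to the methoxy group, on the carbon that must carry OH, and with C–H where the chain belongs. Correcting this would need the opposite carbonyl selectivity plus a later ring hydroxylation, and a C17 diyne that must itself be made.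

Key step: step 4

Route in one sentence: two molecules of the preformed hydroxy(methoxy)methylbenzoquinone 5 are attached to the two ends of pentadecanedioic acid 6 by a twofold silver-catalysed decarboxylative radical C–H alkylation.

## Steps

Step 1
Reactants: 1 3-methoxy-2-methylphenol
Product: 2 2-methoxy-3-methylcyclohexa-2,5-diene-1,4-dione
Conditions: (KO3S)2NO (2.2 equiv), KH2PO4, H2O/acetone, 0 °C to rt
Reagents that add atoms: potassium nitrosodisulfonate (Fremy's salt), [K+].[K+].[O-]S(=O)(=O)N([O])S(=O)(=O)[O-]
Why: Teuber oxidation: the nitroxide radical abstracts the phenolic hydrogen and a second equivalent delivers oxygen to the free para position, so a phenol with an open para carbon should give the para-quinone; the methoxy and methyl groups stay on adjacent carbons.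

Step 2
Reactants: 2 2-methoxy-3-methylcyclohexa-2,5-diene-1,4-dione
Product: 3 5-methoxy-6-methylbenzene-1,2,4-triyl triacetate
Conditions: Ac2O, H2SO4 (cat.), 0 °C to rt
Reagents that add atoms: acetic anhydride, CC(=O)OC(C)=O
Why: Thiele–Winter acetoxylation: acid-catalysed conjugate addition of acetate, enolisation and acetylation of all three oxygens. The methoxy group is conjugated with the C4 carbonyl (vinylogous ester) and deactivates the enone that would lead to attack at C6, so acetate should add at C5, para to the methoxy-bearing carbon; the weaker opposing effect of the ring methyl is the selectivity risk.

Step 3
Reactants: 3 5-methoxy-6-methylbenzene-1,2,4-triyl triacetate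
Product: 5 2-hydroxy-5-methoxy-6-methylcyclohexa-2,5-diene-1,4-dione, via 5-methoxy-6-methylbenzene-1,2,4-triol 4 (not isolated)
Conditions: a) HCl (cat.), MeOH, reflux, N2, then evaporation to dryness; b) FeCl3 (2.2 equiv), H2O/EtOAc, rt
Reagents that add atoms: none
Why: Acid-catalysed transesterification removes the three aryl acetates without touching the aryl methyl ether, and the electron-rich triol 4 is then oxidised by FeCl3 (trivalent iron, two one-electron steps) to the para-quinone, the 2-hydroxy-1,4-quinone being the stable tautomer. Methanol is removed before the oxidation so that the vinylogous acid is not re-esterified.

Step 4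
Reactants: 5 2-hydroxy-5-methoxy-6-methylcyclohexa-2,5-diene-1,4-dione (two molecules incorporated; used in excess); 6 pentadecanedioic acid
Product: 8 3,3'-(tridecane-1,13-diyl)bis(2-hydroxy-5-methoxy-6-methylcyclohexa-2,5-diene-1,4-dione), via 14-quinonyltetradecanoic acid 7 (not isolated)
Conditions: AgNO3 (0.4 equiv), (NH4)2S2O8 (3 equiv, added slowly), MeCN/H2O (1:1), 65 °C; 5 (5 equiv) per 6 (1 equiv)
Reagents that add atoms: none
Why: Peroxydisulfate oxidises AgNO3 (monovalent silver) to divalent silver, which oxidises a carboxylate of 6 to an acyloxy radical that loses CO2 and leaves a nucleophilic primary alkyl radical at the chain terminus. This radical adds to C3 of 5, the only unsubstituted ring carbon and the β-carbon of the C1 enone, to give a radical at C2 stabilised by both the hydroxyl and the C1 carbonyl; oxidation by divalent silver or peroxydisulfate and loss of the C3 proton restore the quinone and give 7. The same sequence at the remaining carboxyl of 7 with a second molecule of 5 gives 8. The closest known reaction type is the silver-catalysed peroxydisulfate decarboxylative C–H alkylation of quinones (a Minisci-type radical substitution), together with the older alkylation of 2-hydroxyquinones by alkyl radicals from diacyl peroxides. No ring is closed and no stereocentre is formed. The selectivity needed is C3 over every other site and twofold over single reaction: the first is secured by the substrate, since 5 has one C–H and its OMe/OH pattern is carried into 8 untouched, so neither a regioisomer nor a polyalkylated ring can arise; the second is pursued by an excess of 5 (recoverable) and slow addition of the oxidant, and residual 7 can be resubmitted. The acid that the oxidant generates keeps 5 in its neutral, less oxidisable form, and the saturated chain carries no other reactive group.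

## Compound list

1 | 3-methoxy-2-methylphenol | COc1cccc(O)c1C | starting material
2 | 2-methoxy-3-methylcyclohexa-2,5-diene-1,4-dione | COC1=C(C)C(=O)C=CC1=O | intermediate
3 | 5-methoxy-6-methylbenzene-1,2,4-triyl triacetate | COc1c(C)c(OC(C)=O)c(OC(C)=O)cc1OC(C)=O | intermediate
4 | 5-methoxy-6-methylbenzene-1,2,4-triol | COc1c(C)c(O)c(O)cc1O | intermediate (not isolated)
5 | 2-hydroxy-5-methoxy-6-methylcyclohexa-2,5-diene-1,4-dione | COC1=C(C)C(=O)C(O)=CC1=O | intermediate
6 | pentadecanedioic acid | OC(=O)CCCCCCCCCCCCCC(O)=O | starting material
7 | 14-(2-hydroxy-5-methoxy-4-methyl-3,6-dioxocyclohexa-1,4-dien-1-yl)tetradecanoic acid | COC1=C(C)C(=O)C(O)=C(CCCCCCCCCCCCCC(O)=O)C1=O | intermediate (not isolated)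
8 | 3,3'-(tridecane-1,13-diyl)bis(2-hydroxy-5-methoxy-6-methylcyclohexa-2,5-diene-1,4-dione) | COC1=C(C)C(=O)C(O)=C(CCCCCCCCCCCCCC2=C(O)C(=O)C(C)=C(OC)C2=O)C1=O | target

## Step count and least certain steps

Total step count: 4. Longest linear sequence: 4 steps (1 to 2 to 3 to 5 to 8); 6 is purchased.

**Step 4 (key step).** The most likely failure is inefficient radical capture at the second chain terminus, combined with oxidative degradation of 5 by sulfate radical anion and loss of the primary radical by hydrogen abstraction. Material would then stop at the stage of 7 or be consumed unproductively. Slow acid hydrolysis of the vinylogous ester in the warm medium is a second concern. The fallback replaces the radical by a polar, organocatalytic bond formation and the acid by an aldehyde; it sets out from 5 and returns at 8. Purchased tridecane-1,13-diol F1 is oxidised (PhI(OAc)2, TEMPO cat., CH2Cl2, rt) to tridecanedial F2. Compound 5 (2.2 equiv), F2 and Hantzsch ester (2.2 equiv) with L-proline (cat.) in CH2Cl2 at rt should then give 8 by a twofold three-component reductive alkylation. Each aldehyde condenses in a Knoevenagel reaction at C3 of 5, the α-carbon of the vinylogous acid and again the only C–H, and the dihydropyridine transfers hydride to the alkylidene formed. The regiochemical guarantee is the same as in the main route.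

**Step 2.** The most likely failure is poor site selectivity in the acetate addition: the ring methyl of 2 directs to C6 against the methoxy group directing to C5, and an isomeric triacetate would carry through to an isomeric hydroxyquinone. The fallback fixes the oxygen pattern by electrophilic aromatic substitution instead of conjugate addition to a quinone; it sets out from 1 and returns at 4, and so at 5. Duff formylation of 1 with excess hexamethylenetetramine in CF3CO2H (reflux, then aqueous acid) should formylate both positions activated by the hydroxyl and the methoxy group; the remaining ring CH is meta to both. This gives 4-hydroxy-6-methoxy-5-methylbenzene-1,3-dicarbaldehyde F3. A twofold Dakin oxidation (H2O2, NaOH aq., 0 °C, N2, then acidification) replaces the two formyl groups, one ortho and one para to the phenol, by hydroxyl to give triol 4, which is oxidised with FeCl3 as in stage b of step 3.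

**Step 3.** The most likely failures are re-esterification of the vinylogous acid by residual methanol during the oxidation, hydrolytic loss of the methoxy group, and oxidative coupling at the free ring carbon of the electron-rich triol under FeCl3. The fallback never leaves the quinone oxidation level, so it needs neither the air-sensitive triol nor a metal oxidant; it sets out from 2 and returns at 5. Oxidative amination of 2 with morpholine (EtOH, air, rt) should place the amine at C5, the adduct being reoxidised by air, to give 2-methoxy-3-methyl-5-(morpholin-4-yl)cyclohexa-2,5-diene-1,4-dione F4. Hydrolysis of the vinylogous amide (dilute aqueous H2SO4, dioxane, 60 °C) then releases 5. This fallback relies on the same directing effect of the methoxy group as step 2 and is meant only for the case in which that selectivity holds but the deacetylation–oxidation does not.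

## Further compounds

F1 | step 4 | tridecane-1,13-diol (purchased) | OCCCCCCCCCCCCCO
F2 | step 4 | tridecanedial | O=CCCCCCCCCCCCCC=O
F3 | step 2 | 4-hydroxy-6-methoxy-5-methylbenzene-1,3-dicarbaldehyde | COc1c(C)c(O)c(C=O)cc1C=O
F4 | step 3 | 2-methoxy-3-methyl-5-(morpholin-4-yl)cyclohexa-2,5-diene-1,4-dione | COC1=C(C)C(=O)C(N2CCOCC2)=CC1=O
A1 | alternative 1 | 1,2,4,5-tetramethoxy-3-methylbenzene | COc1cc(OC)c(OC)c(C)c1OC
A2 | alternative 1 | 1,13-dibromotridecane | BrCCCCCCCCCCCCCBr
A3 | alternative 1 | 1,13-bis(2,3,5,6-tetramethoxy-4-methylphenyl)tridecane | COc1c(C)c(OC)c(OC)c(CCCCCCCCCCCCCc2c(OC)c(OC)c(C)c(OC)c2OC)c1OC
A4 | alternative 1 | 3,3'-(tridecane-1,13-diyl)bis(2,5-dimethoxy-6-methylcyclohexa-2,5-diene-1,4-dione) | COC1=C(C)C(=O)C(OC)=C(CCCCCCCCCCCCCC2=C(OC)C(=O)C(C)=C(OC)C2=O)C1=O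
A5 | alternative 2 | 1-(6-bromohexyl)-2,3,5,6-tetramethoxy-4-methylbenzene | COc1c(C)c(OC)c(OC)c(CCCCCCBr)c1OC
A6 | alternative 2 | 1,13-bis(2,3,5,6-tetramethoxy-4-methylphenyl)tridecan-7-one | COc1c(C)c(OC)c(OC)c(CCCCCCC(=O)CCCCCCc2c(OC)c(OC)c(C)c(OC)c2OC)c1OC
A7 | alternative 3 | heptadeca-1,16-diyne | C#CCCCCCCCCCCCCCC#C
A8 | alternative 3 | 3-methoxy-4-methylcyclobut-3-ene-1,2-dione | COC1=C(C)C(=O)C1=O
A9 | alternative 3 | 4,4'-(heptadeca-1,16-diyne-1,17-diyl)bis(4-hydroxy-3-methoxy-2-methylcyclobut-2-en-1-one), mixture of diastereomers | COC1=C(C)C(=O)C1(O)C#CCCCCCCCCCCCCCC#CC2(O)C(OC)=C(C)C2=O
A10 | alternative 3 | 5,5'-(tridecane-1,13-diyl)bis(2-methoxy-3-methylcyclohexa-2,5-diene-1,4-dione) | COC1=C(C)C(=O)C(CCCCCCCCCCCCCC2=CC(=O)C(OC)=C(C)C2=O)=CC1=O
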